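**Assumption (one line):** the target is drawn as the C12-enol of the 11,12,14-trione; abietane numbering is kept throughout, also after ring B becomes the cyclopentane C5–C6–C8–C9–C10 with C7 exocyclic on C6 ("7(8→6)abeo"); commercial (+)-dehydroabietylamine carries the 5α-H/10β-CH3 configuration the target needs.

## Retrosynthetic overview

1. Target ⇒ (enol-ether hydrolysis) 12-O-methyl adduct ⇒ intermolecular Diels–Alder of myrcene across C8=C9 of a ring-B-contracted 12-methoxy abietane quinone aldehyde; the cyclohexene ring is formed last and sets C8 and C9.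
2. Methoxyquinone ⇐ Teuber oxidation of an 11-hydroxy-12-methoxy arene ⇐ directed ortho-lithiation/oxidation.
3. Cyclopentane ring B with its α-CHO carbon ⇐ Tl(III) oxidative ring contraction (aryl 1,2-shift) of the Δ6 styrene ⇐ DDQ dehydrogenation of ferruginol methyl ether.
4. Ferruginol methyl ether ⇐ C12 bromination/Cu methoxylation of dehydroabietane ⇐ reductive deamination of (+)-dehydroabietylamine, which supplies rings A and C and the C5/C10 stereocentres.
5. Ring order: A and C bought; B by contraction; quinone by oxidation; cyclohexene by [4+2].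

## Route

**Step 1**
Reactants: 1 (+)-dehydroabietylamine
Product: 3 abieta-8,11,13-triene (dehydroabietane), via alkyldiazene 2 (not isolated)
Conditions: N-(benzyloxy)-N-(pivaloyloxy)-4-(trifluoromethyl)benzamide (1.3 equiv), THF, 45 °C
Reagents that add atoms: none
Why: The primary amine is N-aminated by the anomeric amide and the adduct collapses to a monoalkyldiazene that loses N2 (reductive deamination), turning C18 into the second C4 methyl while C5 and C10 are untouched.

**Step 2**
Reactants: 3 abieta-8,11,13-triene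
Product: 4 12-bromoabieta-8,11,13-triene
Conditions: NBS (1.05 equiv), MeCN, rt, dark
Reagents that add atoms: N-bromosuccinimide, O=C1CCC(=O)N1Br
Why: Electrophilic aromatic bromination goes to C12, which is para to the C8 alkyl group and free of the peri hindrance at C11 and the double flanking at C14, the selectivity I recall for the dehydroabietate series.

**Step 3**
Reactants: 4 12-bromoabieta-8,11,13-triene
Product: 5 12-methoxyabieta-8,11,13-triene (ferruginol methyl ether)
Conditions: NaOMe, CuI (20 mol %), DMF/MeOH, 120 °C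
Reagents that add atoms: sodium methoxide, [Na+].[O-]C
Why: Copper-catalysed Ullmann-type methoxylation replaces the aryl bromide and tolerates the ortho isopropyl group.

**Step 4**
Reactants: 5 12-methoxyabieta-8,11,13-triene
Product: 6 12-methoxyabieta-6,8,11,13-tetraene
Conditions: DDQ (1.2 equiv), 1,4-dioxane (dry), 80 °C
Reagents that add atoms: none
Why: DDQ abstracts hydride from C7, the benzylic position para to the methoxy group, and loss of H-6 gives the Δ6 styrene (benzylic dehydrogenation).

**Step 5**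
Reactants: 6 12-methoxyabieta-6,8,11,13-tetraene
Product: 8 7,7,12-trimethoxy-7(8→6)abeo-abieta-8,11,13-triene, via oxythallation adduct 7 (not isolated)
Conditions: Tl(NO3)3·3H2O (1.1 equiv), MeOH/HC(OMe)3 1:1, 0 °C, 15 min; NaHCO3
Reagents that add atoms: methanol, CO
Why: Tl(III) adds to C6 from the open α face (the β face is blocked by the axial C19 and C20 methyls) with methanol entering at benzylic C7, and the equatorial C6–Tl bond, antiperiplanar to C7–C8, is displaced by 1,2-shift of the p-methoxyaryl carbon C8 (oxidative semipinacol ring contraction) with inversion at C6, which places the dimethoxymethyl group α (6β-H).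

**Step 6**
Reactants: 8 7,7,12-trimethoxy-7(8→6)abeo-abieta-8,11,13-triene
Product: 11 7,7,12-trimethoxy-7(8→6)abeo-abieta-8,11,13-trien-11-ol, via 11-lithio arene 9 (not isolated), via dimethyl arylboronate 10 (not isolated)
Conditions: s-BuLi, TMEDA, Et2O, −78 → 0 °C; B(OMe)3, −78 °C → rt; 30% H2O2, aq NaOH, 0 °C
Reagents that add atoms: hydrogen peroxide, OO
Why: The methoxy group directs lithiation to C11, its only free ortho position, and borylation followed by peroxide oxidation gives the phenol (directed ortho-metalation/boronate oxidation), the acetal being inert to base.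

**Step 7**
Reactants: 11 7,7,12-trimethoxy-7(8→6)abeo-abieta-8,11,13-trien-11-ol
Product: 13 12-methoxy-11,14-dioxo-7(8→6)abeo-abieta-8,12-dien-7-al, via quinone dimethyl acetal 12 (not isolated)
Conditions: (KSO3)2NO (2.5 equiv), KH2PO4, acetone/H2O, rt; then 2 M HCl, rt, 1 h
Reagents that add atoms: Fremy's salt, [K+].[K+].[O]N(S(=O)(=O)[O-])S(=O)(=O)[O-]; water, O
Why: Fremy's salt oxidises the guaiacol-type phenol at its free para position C14 to the 2-methoxy-p-quinone (Teuber oxidation), and brief aqueous acid then hydrolyses the dimethyl acetal, leaving the 6α-CHO, which is trans to C4 and therefore the thermodynamic arrangement.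

**Step 8**
Reactants: 13 12-methoxy-11,14-dioxo-7(8→6)abeo-abieta-8,12-dien-7-al; 14 myrcene
Product: 15 12-methoxy-11,14-dioxo-8α,9α-[2-(4-methylpent-3-en-1-yl)but-2-ene-1,4-diyl]-7(8→6)abeo-abiet-12-en-7-al
Conditions: BF3·OEt2 (1.1 equiv), myrcene (5 equiv), CH2Cl2, −78 → −20 °C
Reagents that add atoms: none
Why: In this Lewis-acid-promoted Diels–Alder reaction monodentate BF3 binds the more basic vinylogous-ester carbonyl C14=O, so C9 (β to C14) becomes the electrophilic terminus and bonds to the 3-methylene carbon of myrcene ("para" rule), while the diene adds to the α face of C8=C9, anti to the axial C10 methyl, setting both quaternary centres with the new ring α.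

**Step 9**
Reactants: 15 the 12-O-methyl adduct
Product: 16 target (CNP0239256.1)
Conditions: LiOH (3 equiv), THF/H2O 3:1, 0 °C → rt; 1 M HCl to pH 3, 0 °C
Reagents that add atoms: lithium hydroxide, [Li+].[OH-]
Why: Hydroxide adds to C12 of the vinylogous ester and expels methoxide (addition–elimination hydrolysis of the diosphenol methyl ether), acidification gives the C12 enol, and C6 keeps its thermodynamically preferred α-CHO.

## Compound list

1 | (+)-dehydroabietylamine (abieta-8,11,13-trien-18-amine; 4β-CH3, 5α-H, 10β-CH3) | CC(C)C1=CC2=C(C=C1)[C@@]3(C)CCC[C@@](C)(CN)[C@@H]3CC2 | starting material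
2 | abieta-8,11,13-trien-18-yldiazene | CC(C)C1=CC2=C(C=C1)[C@@]3(C)CCC[C@@](C)(CN=N)[C@@H]3CC2 | intermediate
3 | abieta-8,11,13-triene (5α-H, 10β-CH3) | CC(C)C1=CC2=C(C=C1)[C@@]3(C)CCCC(C)(C)[C@@H]3CC2 | intermediate
4 | 12-bromoabieta-8,11,13-triene | CC(C)C1=CC2=C(C=C1Br)[C@@]3(C)CCCC(C)(C)[C@@H]3CC2 | intermediate
5 | 12-methoxyabieta-8,11,13-triene (ferruginol methyl ether) | CC(C)C1=CC2=C(C=C1OC)[C@@]3(C)CCCC(C)(C)[C@@H]3CC2 | intermediate
6 | 12-methoxyabieta-6,8,11,13-tetraene | CC(C)C1=CC2=C(C=C1OC)[C@@]3(C)CCCC(C)(C)[C@@H]3C=C2 | intermediate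
7 | 6α-(dinitratothallio)-7,12-dimethoxyabieta-8,11,13-triene (C7 configuration not defined) | CC(C)C1=CC2=C(C=C1OC)[C@@]3(C)CCCC(C)(C)[C@@H]3[C@@H]([Tl](O[N+](=O)[O-])O[N+](=O)[O-])C2OC | intermediate
8 | 7,7,12-trimethoxy-7(8→6)abeo-abieta-8,11,13-triene (5α-H, 6β-H, 10β-CH3) | CC(C)C1=CC2=C(C=C1OC)[C@@]3(C)CCCC(C)(C)[C@@H]3[C@H]2C(OC)OC | intermediate
9 | 11-lithio derivative of 8 | CC(C)C1=CC2=C(C([Li])=C1OC)[C@@]3(C)CCCC(C)(C)[C@@H]3[C@H]2C(OC)OC | intermediate
10 | dimethyl 11-boronate of 8 | CC(C)C1=CC2=C(C(B(OC)OC)=C1OC)[C@@]3(C)CCCC(C)(C)[C@@H]3[C@H]2C(OC)OC | intermediate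
11 | 7,7,12-trimethoxy-7(8→6)abeo-abieta-8,11,13-trien-11-ol | CC(C)C1=CC2=C(C(O)=C1OC)[C@@]3(C)CCCC(C)(C)[C@@H]3[C@H]2C(OC)OC | intermediate
12 | 7,7,12-trimethoxy-7(8→6)abeo-abieta-8,12-diene-11,14-dione | CC(C)C1=C(OC)C(=O)C2=C(C1=O)[C@H](C(OC)OC)[C@H]3C(C)(C)CCC[C@]23C | intermediate
13 | 12-methoxy-11,14-dioxo-7(8→6)abeo-abieta-8,12-dien-7-al (5α-H, 6β-H, 10β-CH3) | CC(C)C1=C(OC)C(=O)C2=C(C1=O)[C@H](C=O)[C@H]3C(C)(C)CCC[C@]23C | intermediate
14 | myrcene (7-methyl-3-methyleneocta-1,6-diene) | CC(C)=CCCC(=C)C=C | starting material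
15 | 12-O-methyl Diels–Alder adduct (new cyclohexene ring α on C8/C9, its substituted alkene carbon joined through CH2 to C9; 6α-CHO) | CC(C)=CCCC1=CC[C@@]23C(=O)C(C(C)C)=C(OC)C(=O)[C@]2(C1)[C@@]1(C)CCCC(C)(C)[C@@H]1[C@H]3C=O | intermediate
16 | CNP0239256.1 | CC(C)=CCCC1=CC[C@@]23C(=O)C(C(C)C)=C(O)C(=O)[C@]2(C1)[C@@]1(C)CCCC(C)(C)[C@@H]1[C@H]3C=O | target

## Count and risks

Total steps: 9. Longest linear sequence: 9 (myrcene is used as bought).

**Step 8 (Diels–Alder)** is the most likely to fail. The dienophile is tetrasubstituted, the regiochemistry rests on BF3 sitting on C14=O rather than on the intrinsically more activating C11=O, and the free aldehyde can undergo Lewis-acid ene/Prins chemistry with the new ring alkene or with myrcene. The fallback removes the aldehyde from the Lewis-acid step so that more BF3 and a higher temperature can be used. It sets out from 12, isolated by leaving out the acid treatment of step 7. Transacetalisation with ethylene glycol and PPTS in CH2Cl2 gives the dioxolane-protected methoxyquinone F1. The BF3·OEt2-promoted cycloaddition with 14 at −78 → −40 °C then gives the dioxolane-protected adduct F2. PPTS in wet acetone at 50 °C frees the aldehyde, and the route is rejoined at 15.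

**Step 5 (ring contraction)** may stop at solvent capture of the thallium adduct or fail to form the strained trans-fused cyclopentane. The fallback replaces the cationic aryl shift by a Wolff rearrangement and sets out from 5, skipping step 4. Benzylic oxidation with CrO3 in AcOH gives 12-methoxyabieta-8,11,13-trien-7-one F3. Detrifluoroacetylative diazo transfer (LiHMDS, CF3CO2CH2CF3; then MsN3, Et3N) gives the 6-diazo-7-ketone F4. Photolysis in MeOH, followed by NaOMe equilibration, gives the ring-contracted 6α methyl ester F5. DIBAL-H at −78 °C gives the aldehyde F6, and HC(OMe)3 with PPTS in MeOH returns to the route at 8.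

**Step 6 (ortho-lithiation)** may be slow at the hindered C11 position or may compete with benzylic deprotonation. The fallback sets out from 8 and replaces C–H deprotonation by electrophilic substitution and halogen–metal exchange. NBS in MeCN brominates the only activated free position to give the 11-bromo acetal F7. t-BuLi at −78 °C then gives the aryllithium, and the route is rejoined at 9.

## Further compounds

F1 | step 8 | 7,7-ethylenedioxy-12-methoxy-7(8→6)abeo-abieta-8,12-diene-11,14-dione | CC(C)C1=C(OC)C(=O)C2=C(C1=O)[C@H](C4OCCO4)[C@H]3C(C)(C)CCC[C@]23C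
F2 | step 8 | 1,3-dioxolane acetal of adduct 15 | CC(C)=CCCC1=CC[C@@]23C(=O)C(C(C)C)=C(OC)C(=O)[C@]2(C1)[C@@]1(C)CCCC(C)(C)[C@@H]1[C@H]3C4OCCO4
F3 | step 5 | 12-methoxyabieta-8,11,13-trien-7-one | CC(C)C1=CC2=C(C=C1OC)[C@@]3(C)CCCC(C)(C)[C@@H]3CC2=O
F4 | step 5 | 6-diazo-12-methoxyabieta-8,11,13-trien-7-one | CC(C)C1=CC2=C(C=C1OC)[C@@]3(C)CCCC(C)(C)[C@@H]3C(=[N+]=[N-])C2=O
F5 | step 5 | methyl 12-methoxy-7(8→6)abeo-abieta-8,11,13-trien-7-oate (6β-H) | CC(C)C1=CC2=C(C=C1OC)[C@@]3(C)CCCC(C)(C)[C@@H]3[C@H]2C(=O)OC
F6 | step 5 | 12-methoxy-7(8→6)abeo-abieta-8,11,13-trien-7-al (6β-H) | CC(C)C1=CC2=C(C=C1OC)[C@@]3(C)CCCC(C)(C)[C@@H]3[C@H]2C=O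
F7 | step 6 | 11-bromo-7,7,12-trimethoxy-7(8→6)abeo-abieta-8,11,13-triene | CC(C)C1=CC2=C(C(Br)=C1OC)[C@@]3(C)CCCC(C)(C)[C@@H]3[C@H]2C(OC)OC
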